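The tetrahydrofuran (O1; C2 bearing the 4-hydroxy-3-methoxyphenyl ring; C3–Me; C4–Me; C5–aryl) is closed at C2–C3. The route exploits the fact that C2 is a benzylic ether carbon on an electron-rich 4-oxy-3-methoxyphenyl ring: in an open-chain benzyl ether its C–H is abstracted by DDQ, and the resulting oxocarbenium ion is captured by a tethered (Z)-enol acetate. This forms C2–C3 and sets both centres under control of C4 and C5, which come from an anti-selective propargylation. The formyl group left at C3 is reduced to the methyl group, and the threo aryl ether side chain is added by SN2 displacement and ketone reduction.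

Key step: step 7

Remark: compounds 3, 7, 16, 18 and 4-(benzyloxy)-3-methoxybenzaldehyde are taken as commercial; the tetrahydrofuran locants O1, C2 (guaiacyl carbon), C3, C4, C5 are used throughout the discussion.

**Step 1**
Reactants: 1 vanillin
Product: 2 4-formyl-2-methoxyphenyl pivalate
Conditions: PivCl, Et3N, DMAP (cat.), CH2Cl2, 0 °C to rt
Reagents that add atoms: pivaloyl chloride, CC(C)(C)C(Cl)=O
Why: O-acylation of the phenol; the pivalate keeps this ring electron-poor, so that later DDQ oxidation and benzylic ionization should occur only on the other aryl ring, and it should survive NaBH4.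

**Step 2**
Reactants: 3 (S)-but-3-yn-2-ol
Product: 4 (S)-but-3-yn-2-yl methanesulfonate
Conditions: MsCl, Et3N, CH2Cl2, −78 to 0 °C
Reagents that add atoms: methanesulfonyl chloride, CS(Cl)(=O)=O
Why: O-sulfonylation forms only the O–S bond, so the stereocentre is retained.

**Step 3**
Reactants: 2 4-formyl-2-methoxyphenyl pivalate, 4 (S)-but-3-yn-2-yl methanesulfonate
Product: 6 4-[(1R,2R)-1-hydroxy-2-methylbut-3-yn-1-yl]-2-methoxyphenyl pivalate, via allenylzinc mesylate 5 (not isolated)
Conditions: Pd(OAc)2 (5 mol %), PPh3 (5 mol %), Et2Zn (3 equiv), THF, −78 to −20 °C; aq. NH4Cl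
Reagents that add atoms: none
Why: Pd-catalysed, zinc-mediated propargylation: zerovalent palladium formed in the flask opens mesylate 4 anti (SN2′), transmetalation gives the configurationally stable allenylzinc 5, and this adds to the aldehyde through a cyclic SE2′ transition state with the aryl group equatorial, so that the new C–C bond forms opposite to the departed mesylate (2R) and the carbinol centre is set anti to the methyl group (1R).

**Step 4**
Reactants: 7 4-(benzyloxy)-3-methoxybenzyl alcohol
Product: 8 4-(benzyloxy)-3-methoxybenzyl 2,2,2-trichloroacetimidate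
Conditions: Cl3CCN, DBU (10 mol %), CH2Cl2, 0 °C
Reagents that add atoms: trichloroacetonitrile, ClC(Cl)(Cl)C#N
Why: Base-catalysed addition of the alcohol to the electron-poor nitrile gives the imidate, used without storage.

**Step 5**
Reactants: 6 4-[(1R,2R)-1-hydroxy-2-methylbut-3-yn-1-yl]-2-methoxyphenyl pivalate, 8 4-(benzyloxy)-3-methoxybenzyl 2,2,2-trichloroacetimidate
Product: 9 4-[(1R,2R)-1-{[4-(benzyloxy)-3-methoxybenzyl]oxy}-2-methylbut-3-yn-1-yl]-2-methoxyphenyl pivalate
Conditions: La(OTf)3 (5 mol %), toluene, rt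
Reagents that add atoms: none
Why: Acid-catalysed benzylation with a trichloroacetimidate (the stabilized 4-benzyloxy-3-methoxybenzyl cation is captured by the secondary alcohol), run without base so that the aryl pivalate and the alkyne C–H stay untouched; no stereocentre is involved.

**Step 6**
Reactants: 9 4-[(1R,2R)-1-{[4-(benzyloxy)-3-methoxybenzyl]oxy}-2-methylbut-3-yn-1-yl]-2-methoxyphenyl pivalate
Product: 10 (1Z,3R,4R)-4-{[4-(benzyloxy)-3-methoxybenzyl]oxy}-4-[3-methoxy-4-(pivaloyloxy)phenyl]-3-methylbut-1-en-1-yl acetate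
Conditions: AcOH (1.5 equiv), [RuCl2(p-cymene)]2 (1 mol %), P(4-ClC6H4)3 (3 mol %), DMAP (4 mol %), toluene, 60 °C
Reagents that add atoms: acetic acid, CC(=O)O
Why: Ru-catalysed anti-Markovnikov addition of a carboxylic acid to a terminal alkyne through a ruthenium vinylidene, in which acetate attacks the vinylidene α-carbon and protonolysis of the vinyl–ruthenium bond should give the (Z)-enol ester.

**Step 7**
Reactants: 10 (1Z,3R,4R)-4-{[4-(benzyloxy)-3-methoxybenzyl]oxy}-4-[3-methoxy-4-(pivaloyloxy)phenyl]-3-methylbut-1-en-1-yl acetate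
Product: 13 4-[(2R,3R,4S,5S)-5-[4-(benzyloxy)-3-methoxyphenyl]-4-(hydroxymethyl)-3-methyltetrahydrofuran-2-yl]-2-methoxyphenyl pivalate, via oxocarbenium ion 11 (not isolated), via tetrahydrofuran-3-carbaldehyde 12 (not isolated)
Conditions: DDQ (1.2 equiv), 2,6-dichloropyridine (3 equiv), LiClO4, 4 Å MS, ClCH2CH2Cl, −20 °C; then MeOH, NaBH4, −20 to 0 °C; aq. NaHCO3
Reagents that add atoms: none
Why: Proposed new method: DDQ should form a charge-transfer complex with the electron-rich 4-benzyloxy-3-methoxyphenyl ring and abstract hydride from its OCH2 group to give the (E)-oxocarbenium ion 11, whose carbon is attacked by the β-carbon of the tethered (Z)-enol acetate; loss of the acetyl group gives aldehyde 12, which is reduced in the same flask before its α-centre can epimerize. The closest known reaction types are the DDQ-mediated oxidative C–H cleavage of 4-alkoxybenzyl ethers with enol acetate capture, established for six-membered tetrahydropyran-4-ones, and the Lewis acid-mediated ring contraction of 4,5-dihydro-1,3-dioxepines, which passes through the same oxocarbenium/(Z)-enol pair and gives 2,3-cis-tetrahydrofuran-3-carbaldehydes; new here is the five-membered closure from an oxidatively generated cation and an aldehyde enol acetate. The tetrahydrofuran is closed in a 5-(enolexo)-endo-trig mode, the C=O+ bond lying inside and the enol C=C outside the new ring. C2 is controlled by the (E)-geometry of the oxocarbenium ion together with the pseudo-equatorial C5 aryl group in the envelope transition state (2,5-cis), and C3 by allylic 1,3-strain in the (Z)-enol acetate, which keeps the C4–H bond eclipsed with the enol double bond so that the formyl carbon ends trans to the C4 methyl group and therefore cis to the C2 aryl group. The step needs chemoselective hydride abstraction at the OCH2 group and not at C5–H or at the new C2–H, which the electron-poor pivaloyloxy ring, the inductive effect of the formyl group, the near-stoichiometric DDQ charge and the low temperature should secure, and it needs bond formation through the enol β-carbon and not a 2-oxonia-Cope pathway, which the polarization of the enol acetate should secure.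

**Step 8**
Reactants: 13 4-[(2R,3R,4S,5S)-5-[4-(benzyloxy)-3-methoxyphenyl]-4-(hydroxymethyl)-3-methyltetrahydrofuran-2-yl]-2-methoxyphenyl pivalate
Product: 14 4-[(2R,3R,4S,5S)-5-[4-(benzyloxy)-3-methoxyphenyl]-3-methyl-4-(tosyloxymethyl)tetrahydrofuran-2-yl]-2-methoxyphenyl pivalate
Conditions: TsCl, Et3N, DMAP (cat.), CH2Cl2, 0 °C to rt
Reagents that add atoms: 4-methylbenzenesulfonyl chloride, Cc1ccc(cc1)S(Cl)(=O)=O
Why: Sulfonylation of the primary alcohol; the ring stereocentres are not touched.

**Step 9**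
Reactants: 14 4-[(2R,3R,4S,5S)-5-[4-(benzyloxy)-3-methoxyphenyl]-3-methyl-4-(tosyloxymethyl)tetrahydrofuran-2-yl]-2-methoxyphenyl pivalate
Product: 15 4-[(2R,3R,4R,5S)-5-[4-(benzyloxy)-3-methoxyphenyl]-3,4-dimethyltetrahydrofuran-2-yl]-2-methoxyphenol
Conditions: LiBHEt3 (6 equiv), THF, 0 °C to rt; aq. NH4Cl
Reagents that add atoms: none
Why: SN2 hydride displacement of the primary tosylate should give the C3 methyl group and, in the same operation, reductive cleavage of the aryl pivalate should release the phenol needed for the side chain; no stereocentre is involved.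

**Step 10**
Reactants: 16 ethyl (S)-lactate
Product: 17 (S)-2-hydroxy-1-(pyrrolidin-1-yl)propan-1-one
Conditions: pyrrolidine (2 equiv, neat), rt
Reagents that add atoms: pyrrolidine, C1CCNC1
Why: Aminolysis of the activated α-hydroxy ester by a secondary amine; the stereocentre is not involved.

**Step 11**
Reactants: 17 (S)-2-hydroxy-1-(pyrrolidin-1-yl)propan-1-one, 18 1-(benzyloxy)-4-bromo-2-methoxybenzene
Product: 20 (S)-1-[4-(benzyloxy)-3-methoxyphenyl]-2-hydroxypropan-1-one, via arylmagnesium bromide 19 (not isolated)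
Conditions: 18, Mg, THF, rt; separately 17, i-PrMgCl (1.0 equiv), THF, −20 °C, then 19 (1.5 equiv), 0 °C to rt; aq. NH4Cl
Reagents that add atoms: none
Why: Grignard addition to the tertiary amide should stop at the tetrahedral magnesium hemiaminal, chelated by the neighbouring magnesium alkoxide, which collapses to the ketone only on work-up, so neither over-addition nor loss of the α-stereocentre is expected.

**Step 12**
Reactants: 20 (S)-1-[4-(benzyloxy)-3-methoxyphenyl]-2-hydroxypropan-1-one
Product: 21 (S)-1-[4-(benzyloxy)-3-methoxyphenyl]-1-oxopropan-2-yl 4-methylbenzenesulfonate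
Conditions: TsCl, Et3N, DMAP (cat.), CH2Cl2, 0 °C
Reagents that add atoms: 4-methylbenzenesulfonyl chloride, Cc1ccc(cc1)S(Cl)(=O)=O
Why: O-sulfonylation with retention turns the lactate-derived hydroxyl into a leaving group.

**Step 13**
Reactants: 15 4-[(2R,3R,4R,5S)-5-[4-(benzyloxy)-3-methoxyphenyl]-3,4-dimethyltetrahydrofuran-2-yl]-2-methoxyphenol, 21 (S)-1-[4-(benzyloxy)-3-methoxyphenyl]-1-oxopropan-2-yl 4-methylbenzenesulfonate
Product: 22 (2R)-1-[4-(benzyloxy)-3-methoxyphenyl]-2-{4-[(2R,3R,4R,5S)-5-[4-(benzyloxy)-3-methoxyphenyl]-3,4-dimethyltetrahydrofuran-2-yl]-2-methoxyphenoxy}propan-1-one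
Conditions: K2CO3 (2 equiv), DMF, 0 °C to rt
Reagents that add atoms: none
Why: Williamson-type SN2 displacement of the α-keto secondary tosylate by the phenoxide with inversion sets the (R)-configured aryl ether carbon; the mild carbonate base at low temperature should limit enolization of electrophile and product.

**Step 14**
Reactants: 22 (2R)-1-[4-(benzyloxy)-3-methoxyphenyl]-2-{4-[(2R,3R,4R,5S)-5-[4-(benzyloxy)-3-methoxyphenyl]-3,4-dimethyltetrahydrofuran-2-yl]-2-methoxyphenoxy}propan-1-one
Product: 23 (1R,2R)-1-[4-(benzyloxy)-3-methoxyphenyl]-2-{4-[(2R,3R,4R,5S)-5-[4-(benzyloxy)-3-methoxyphenyl]-3,4-dimethyltetrahydrofuran-2-yl]-2-methoxyphenoxy}propan-1-ol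
Conditions: (R)-2-methyl-CBS-oxazaborolidine (0.3 equiv), BH3·SMe2 (1.2 equiv), THF, −20 °C; MeOH
Reagents that add atoms: none
Why: Corey–Bakshi–Shibata reduction, in which the (R)-oxazaborolidine (aryl as the large group) delivers hydride to the face that gives the (1R)-carbinol; this is also the sense of the polar Felkin–Anh preference of the α-aryloxy ketone, so reagent and substrate control should reinforce each other to give the threo alcohol.

**Step 15**
Reactants: 23 (1R,2R)-1-[4-(benzyloxy)-3-methoxyphenyl]-2-{4-[(2R,3R,4R,5S)-5-[4-(benzyloxy)-3-methoxyphenyl]-3,4-dimethyltetrahydrofuran-2-yl]-2-methoxyphenoxy}propan-1-ol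
Product: 24 4-[(1R,2R)-1-hydroxy-2-{4-[(2R,3R,4R,5S)-5-(4-hydroxy-3-methoxyphenyl)-3,4-dimethyltetrahydrofuran-2-yl]-2-methoxyphenoxy}propyl]-2-methoxyphenol (CNP0171079.2)
Conditions: H2 (1 atm), Pd/C (10 wt %), EtOAc, rt
Reagents that add atoms: none
Why: Hydrogenolysis of the two aryl benzyl ethers under neutral conditions at low pressure should release both phenols, because aryl benzyl ethers are cleaved much faster than the benzylic C–O bonds of the tetrahydrofuran and of the secondary alcohol.

**Compound list**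

1 | vanillin | COc1cc(C=O)ccc1O | starting material
2 | 4-formyl-2-methoxyphenyl pivalate | COc1cc(C=O)ccc1OC(=O)C(C)(C)C | intermediate
3 | (S)-but-3-yn-2-ol | C[C@H](O)C#C | starting material
4 | (S)-but-3-yn-2-yl methanesulfonate | C[C@H](OS(C)(=O)=O)C#C | intermediate
5 | (aR)-buta-1,2-dien-1-ylzinc methanesulfonate (formed in the flask) | [H]C(C)=[C@@]=C([H])[Zn]OS(C)(=O)=O | intermediate
6 | 4-[(1R,2R)-1-hydroxy-2-methylbut-3-yn-1-yl]-2-methoxyphenyl pivalate | COc1cc(ccc1OC(=O)C(C)(C)C)[C@@H]([C@H](C)C#C)O | intermediate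
7 | 4-(benzyloxy)-3-methoxybenzyl alcohol | COc1cc(CO)ccc1OCc1ccccc1 | starting material
8 | 4-(benzyloxy)-3-methoxybenzyl 2,2,2-trichloroacetimidate | COc1cc(COC(=N)C(Cl)(Cl)Cl)ccc1OCc1ccccc1 | intermediate
9 | 4-[(1R,2R)-1-{[4-(benzyloxy)-3-methoxybenzyl]oxy}-2-methylbut-3-yn-1-yl]-2-methoxyphenyl pivalate | COc1cc(ccc1OC(=O)C(C)(C)C)[C@@H]([C@H](C)C#C)OCc1ccc(OCc2ccccc2)c(OC)c1 | intermediate
10 | (1Z,3R,4R)-4-{[4-(benzyloxy)-3-methoxybenzyl]oxy}-4-[3-methoxy-4-(pivaloyloxy)phenyl]-3-methylbut-1-en-1-yl acetate | COc1cc(ccc1OC(=O)C(C)(C)C)[C@@H]([C@H](C)/C=C\OC(C)=O)OCc1ccc(OCc2ccccc2)c(OC)c1 | intermediate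
11 | (E)-oxocarbenium ion derived from 10 by loss of hydride from the OCH2 group (formed in the flask; counter-ion is the hydroquinone anion of DDQ) | COc1cc(ccc1OC(=O)C(C)(C)C)[C@@H]([C@H](C)/C=C\OC(C)=O)/[O+]=C/c1ccc(OCc2ccccc2)c(OC)c1 | intermediate
12 | (2S,3R,4R,5R)-2-[4-(benzyloxy)-3-methoxyphenyl]-5-[3-methoxy-4-(pivaloyloxy)phenyl]-4-methyltetrahydrofuran-3-carbaldehyde (formed in the flask) | COc1cc(ccc1OC(=O)C(C)(C)C)[C@@H]1O[C@H](c2ccc(OCc3ccccc3)c(OC)c2)[C@H](C=O)[C@H]1C | intermediate
13 | 4-[(2R,3R,4S,5S)-5-[4-(benzyloxy)-3-methoxyphenyl]-4-(hydroxymethyl)-3-methyltetrahydrofuran-2-yl]-2-methoxyphenyl pivalate | COc1cc(ccc1OC(=O)C(C)(C)C)[C@@H]1O[C@H](c2ccc(OCc3ccccc3)c(OC)c2)[C@H](CO)[C@H]1C | intermediate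
14 | 4-[(2R,3R,4S,5S)-5-[4-(benzyloxy)-3-methoxyphenyl]-3-methyl-4-(tosyloxymethyl)tetrahydrofuran-2-yl]-2-methoxyphenyl pivalate | COc1cc(ccc1OC(=O)C(C)(C)C)[C@@H]1O[C@H](c2ccc(OCc3ccccc3)c(OC)c2)[C@H](COS(=O)(=O)c2ccc(C)cc2)[C@H]1C | intermediate
15 | 4-[(2R,3R,4R,5S)-5-[4-(benzyloxy)-3-methoxyphenyl]-3,4-dimethyltetrahydrofuran-2-yl]-2-methoxyphenol | COc1cc(ccc1O)[C@@H]1O[C@H](c2ccc(OCc3ccccc3)c(OC)c2)[C@H](C)[C@H]1C | intermediate
16 | ethyl (S)-lactate | C[C@H](O)C(=O)OCC | starting material
17 | (S)-2-hydroxy-1-(pyrrolidin-1-yl)propan-1-one | C[C@H](O)C(=O)N1CCCC1 | intermediate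
18 | 1-(benzyloxy)-4-bromo-2-methoxybenzene | COc1cc(Br)ccc1OCc1ccccc1 | starting material
19 | [4-(benzyloxy)-3-methoxyphenyl]magnesium bromide (formed in the flask) | COc1cc([Mg]Br)ccc1OCc1ccccc1 | intermediate
20 | (S)-1-[4-(benzyloxy)-3-methoxyphenyl]-2-hydroxypropan-1-one | C[C@H](O)C(=O)c1ccc(OCc2ccccc2)c(OC)c1 | intermediate
21 | (S)-1-[4-(benzyloxy)-3-methoxyphenyl]-1-oxopropan-2-yl 4-methylbenzenesulfonate | C[C@H](OS(=O)(=O)c1ccc(C)cc1)C(=O)c1ccc(OCc2ccccc2)c(OC)c1 | intermediate
22 | (2R)-1-[4-(benzyloxy)-3-methoxyphenyl]-2-{4-[(2R,3R,4R,5S)-5-[4-(benzyloxy)-3-methoxyphenyl]-3,4-dimethyltetrahydrofuran-2-yl]-2-methoxyphenoxy}propan-1-one | COc1cc(C(=O)[C@@H](C)Oc2ccc([C@@H]3O[C@H](c4ccc(OCc5ccccc5)c(OC)c4)[C@H](C)[C@H]3C)cc2OC)ccc1OCc1ccccc1 | intermediate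
23 | (1R,2R)-1-[4-(benzyloxy)-3-methoxyphenyl]-2-{4-[(2R,3R,4R,5S)-5-[4-(benzyloxy)-3-methoxyphenyl]-3,4-dimethyltetrahydrofuran-2-yl]-2-methoxyphenoxy}propan-1-ol | COc1cc([C@@H](O)[C@@H](C)Oc2ccc([C@@H]3O[C@H](c4ccc(OCc5ccccc5)c(OC)c4)[C@H](C)[C@H]3C)cc2OC)ccc1OCc1ccccc1 | intermediate
24 | 4-[(1R,2R)-1-hydroxy-2-{4-[(2R,3R,4R,5S)-5-(4-hydroxy-3-methoxyphenyl)-3,4-dimethyltetrahydrofuran-2-yl]-2-methoxyphenoxy}propyl]-2-methoxyphenol | COc1cc([C@@H](O)[C@@H](C)Oc2ccc([C@@H]3O[C@H](c4ccc(O)c(OC)c4)[C@H](C)[C@H]3C)cc2OC)ccc1O | target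

**Step count and risks**

Total step count: 15. Longest linear sequence: 10 steps (steps 1, 3, 5, 6, 7, 8, 9, 13, 14, 15).

Steps most likely to fail:

Step 7 (key step, proposed new method). Possible failures are over-oxidation of the product at its new benzylic C2–H, hydride abstraction at the wrong benzylic position, or poor facial selectivity in the ring closure. The fallback keeps the same bond formation but generates the cation by Lewis acid instead of by oxidation, using known reaction types. It sets out from 6: silylation (TESCl, imidazole, DMF) would give the triethylsilyl ether F1, and the Ru-catalysed addition of acetic acid used in step 6 would give the (Z)-enol acetate F2. Treatment of F2 with commercial 4-(benzyloxy)-3-methoxybenzaldehyde and TMSOTf (CH2Cl2, −78 °C) would form oxocarbenium ion 11 by silyl ether–aldehyde condensation. The Prins/Mukaiyama-type closure of this cation onto the enol derivative is the event known from the TMSOTf-mediated ring contraction of 4,5-dihydro-1,3-dioxepines. It would give aldehyde 12, and reduction with NaBH4 in the same flask would bring the route back at 13.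

Step 6. Possible failures are slow turnover at the α-branched alkyne, Markovnikov addition, or erosion of the Z geometry that step 7 relies on. The fallback sets out from 9: hydroboration with dicyclohexylborane (THF, 0 °C) and oxidation with NaBO3·4H2O would give the aldehyde F3. Enol acetylation (Ac2O, KOAc, 100 °C) would then give the enol acetate as a Z/E mixture, from which the Z isomer is separated, returning to the route at 10.

Step 5. Possible failures are ionization of the very labile imidate faster than capture by the hindered secondary alcohol, with rearrangement to the N-benzyl trichloroacetamide, or acid cleavage of the new ether. The fallback replaces alkylation by reductive etherification and sets out from 6: silylation (TMSCl, imidazole, CH2Cl2) would give the trimethylsilyl ether F4. Treatment of F4 with 4-(benzyloxy)-3-methoxybenzaldehyde, Et3SiH and catalytic TMSOTf (CH2Cl2, −78 °C) would give the benzyl ether directly, returning to the route at 9.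

**Further compounds**

F1 | step 7 | 4-[(1R,2R)-2-methyl-1-(triethylsilyloxy)but-3-yn-1-yl]-2-methoxyphenyl pivalate | COc1cc(ccc1OC(=O)C(C)(C)C)[C@@H]([C@H](C)C#C)O[Si](CC)(CC)CC
F2 | step 7 | (1Z,3R,4R)-4-[3-methoxy-4-(pivaloyloxy)phenyl]-3-methyl-4-(triethylsilyloxy)but-1-en-1-yl acetate | COc1cc(ccc1OC(=O)C(C)(C)C)[C@@H]([C@H](C)/C=C\OC(C)=O)O[Si](CC)(CC)CC
F3 | step 6 | 4-[(1R,2R)-1-{[4-(benzyloxy)-3-methoxybenzyl]oxy}-2-methyl-4-oxobutyl]-2-methoxyphenyl pivalate | COc1cc(ccc1OC(=O)C(C)(C)C)[C@@H]([C@H](C)CC=O)OCc1ccc(OCc2ccccc2)c(OC)c1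
F4 | step 5 | 4-[(1R,2R)-2-methyl-1-(trimethylsilyloxy)but-3-yn-1-yl]-2-methoxyphenyl pivalate | COc1cc(ccc1OC(=O)C(C)(C)C)[C@@H]([C@H](C)C#C)O[Si](C)(C)C
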